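## Analysis of the target

Target 20 is an unsymmetrical bis(indol-3-yl)quinone. A central cyclohexa-2,5-diene-1,4-dione (ring C) carries methoxy groups at C2 and C5, the 2-(2-methylbut-3-en-2-yl)-1H-indol-3-yl unit (indole B) at C3 and a plain 1H-indol-3-yl unit (indole A) at C6. There is no stereocentre and no configured double bond; rotation about the bond from C3 of indole B to C3 of ring C is slow but needs no control. The sensitive groups are the quinone, the two free indole N–H units and the terminal vinyl group on the quaternary carbon. The quinone is reducible, and its methoxy groups are vinylogous esters that hydroxide turns into hydroxyquinones. Indole A is the more oxidisable indole because its C2 is unsubstituted, and the vinyl group is exposed to hydrogenation, Heck arylation and strong acid. Two things make the synthesis hard: a symmetric hexasubstituted core must receive two different indoles, and one of the two ring–ring bonds is very crowded. That bond joins C3 of indole B to C3 of ring C. C3 of ring C lies between a methoxy-bearing carbon and a carbonyl carbon, and C3 of indole B sits next to C2, which holds the quaternary carbon of the 1,1-dimethylallyl group. The plan rests on this feature: the C3(indole B)–C3(ring C) bond is made in the same event that closes the pyrrole ring of indole B at N1–C2, with the quaternary carbon already carried on an alkyne.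

## Retrosynthetic reasoning

20 to 19. The last bond cut is the N–S bond of a 4-methylbenzenesulfonyl (tosyl) group on indole A. The group is kept to the end because it makes indole A, the one with a free C2, inert to the oxidant of the preceding step. On quinone 19 it can be removed by carbonate-mediated alcoholysis, since exchange of methoxy for methoxy at the quinone is degenerate. A dissolving-metal cleavage is not usable at this stage because it would reduce the quinone.

19 to 18. The quinone is traced back to a 1,2,4,5-tetramethoxybenzene ring: two para C–OMe carbons become the carbonyl carbons. Either para pair of methoxy groups leads to the same constitution, so the oxidation has no regiochemical question. The gain is a core that tolerates organolithium, organozinc and palladium chemistry and carbonate bases. The forward step must oxidise this ring with a cerium-based one-electron oxidant in the presence of one free, 2,3-disubstituted indole and one sulfonylated indole.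

18 to 8 and 16. This is the key disconnection: the N1–C2 bond and the C3–aryl bond of indole B are cut together. The fragments are the o-alkynyl trifluoroacetanilide 8 and the aryl iodide 16. The cut is placed here because both crowded positions of indole B are then filled without a bond to a preformed hindered indole; the quaternary carbon is a spectator on the alkyne. The forward step must make an arylpalladium species from 16 add across the alkyne of 8 with the anilide nitrogen, not across the vinyl group. The N-trifluoroacetyl indole 17 formed first loses its acyl group in the flask.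

8 to 7, then to 5 and 6. The trifluoroacetyl group is cut from nitrogen; it is what makes the N–H acidic enough for the key step. The aryl–alkyne bond of 7 is cut by a Sonogashira disconnection to enyne 5 and 2-iodoaniline 6. Coupling is done on the free aniline and acylation afterwards, because the acylated alkyne would cyclise under copper and palladium.

5 to 3 to 1. The terminal alkyne carbon is removed by a Seyferth–Gilbert disconnection in its Ohira–Bestmann form, which leads to aldehyde 4. Aldehyde 4 is volatile and is generated in the flask from Weinreb amide 3, which comes from acid 1 through acid chloride 2. The quaternary carbon carries no hydrogen, so neither 4 nor 2 can enolise or move the double bond into conjugation.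

16 to 15. The C–I bond is cut. The only unsubstituted position of the central ring in 15 lies between two methoxy groups and is the most nucleophilic aromatic carbon of the molecule, since the indole is deactivated by the sulfonyl group. Iodine is introduced after the biaryl bond so that the core never carries two equivalent halogens.

15 to 11 and 12. The biaryl bond is cut by a Negishi disconnection to 3-iodo-1-tosylindole 11 and the arylzinc 14. Arylzinc 14 is made from 1,2,4,5-tetramethoxybenzene 12 by deprotonation between two methoxy groups (aryllithium 13) and transmetalation. A single coupling at a symmetric diiodinated core was set aside, because palladium is released next to the second C–I bond after the first coupling and double coupling competes. The 2,6-dimethoxyaryl nucleophile is used as the zinc reagent because the corresponding boronic acid would be prone to protodeboronation.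

11 to 9. The C3–I and N–S bonds are cut back to indole 9. Iodination at C3 gives 3-iodoindole 10, which is unstable and is sulfonylated in the same flask.

## Alternatives that were turned down

Alternative 1: The central ring is made last, from a four-membered ring. The bond cut joins the carbon that becomes the C–OH next to indole B to the methoxy-bearing carbon next to indole A. In the forward direction the 4-alkenyl-4-hydroxycyclobutenone A1 is heated. Its four-membered ring opens to a dienylketene, a 6π electrocyclisation closes the six-membered ring, and tautomerisation gives the hydroquinone A2, which still carries a SEM group on indole B and a TIPS group on indole A. In its favour, the substitution pattern is fixed by connectivity. The ring also arrives at the hydroquinone level with the two methoxy groups already distinct from the two future carbonyl oxygens, so a mild two-electron oxidation suffices. On this point it is stronger than the chosen route, which needs a cerium oxidant next to an indole. Against it, A1 must be built by two additions of crowded organometallics to a cyclobutenedione. One is the C3 anion of a 2-tert-alkylindole, which means the hindered indole has to be made, protected and metalated beforehand. The other is a β-methoxyvinyl anion of defined geometry, which can lose methoxide to give an alkyne. The SEM group sits on a nitrogen next to the quaternary carbon and would have to be removed from a quinone. The sequence is long and linear. The chosen strategy offers a convergent union of two fragments instead, and a crowded biaryl bond that is formed while a ring closes.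

Alternative 2: Both substituents of indole B are placed on a preformed indole; the bonds cut are C2–C(quaternary) and C3–aryl. In the forward direction the tertiary allyl boronic ester A3 and a 2-lithiated N-Boc indole give the boronate complex A4. The arylpalladium iodide derived from 16 attacks C3 of A4 and triggers a 1,2-shift of the 1,1-dimethylallyl group from boron to C2. Oxidation of the C–B bond and elimination restore the indole and give the N-Boc product A5. In its favour, it uses the same iodide 16 and plain indole, needs no enyne, and joins three components in one operation. In step count it is equal to or shorter than the chosen route. Against it, a tertiary allyl group is a slow migrating group on boron. It can also transfer with allylic transposition, or after a 1,3-boron shift, which would give the linear prenyl isomer with no way to correct it. The dearomatised intermediate would hold a fully substituted C2 next to a C3 bearing the doubly ortho-substituted aryl group. The combination of an aryl halide electrophile with a tertiary allyl migrating group is not covered by the known scope of this reaction type. The chosen strategy offers a reaction class whose scope clearly includes 2-alkyl-3-aryl indoles from aryl iodides, and the quaternary carbon is never formed or moved at the crowded stage.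

Alternative 3: Two bonds of the central ring are cut, so that one half comes from a cyclobutenone and the other from an alkyne. In the forward direction the cyclobutenone A5-type partner A6 is heated with the indolyl ynol ether A7. A6 opens to a vinylketene, which adds to the alkyne in a [2+2] cycloaddition; a second ring opening and a 6π closure give the pentasubstituted phenol A8. The ketene carbonyl carbon bonds to the alkyne carbon bearing indole B, and the methoxy alkyne carbon bonds to the former ketene α-carbon. In its favour, the ring is built with every substituent placed by the polarity of the ketene–ynol ether addition, and two indole-bearing halves are joined convergently. The p-methoxyphenol A8 can be oxidised to the quinone under milder conditions than a tetramethoxybenzene, so on the oxidation step it is stronger than the chosen route. Against it, the alkyne carbon that must bond to the ketene carbonyl carbon carries the 2-tert-alkylindol-3-yl group, so the cycloaddition is sterically very demanding. Fully substituted alkoxyalkynes are also poorer partners than terminal or silylated ones. A6 is a sensitive compound that needs its own multistep synthesis, and A7 again requires the preformed, protected hindered indole. Removal of SEM from the hindered nitrogen remains. The chosen strategy offers short access to both fragments from catalogue compounds, and it solves the hindered-indole problem, where this alternative only moves it.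

Key step: step 8

Remark on the chemistry: enyne 5 is volatile and is meant to be carried forward as an assayed solution; tosyl stands for 4-methylbenzenesulfonyl throughout.

## Route

Step 1
Reactants: 1 2,2-dimethylbut-3-enoic acid
Product: 3 N-methoxy-N,2,2-trimethylbut-3-enamide, via 2,2-dimethylbut-3-enoyl chloride 2 (not isolated)
Conditions: (COCl)2, DMF (cat.), CH2Cl2, 0 °C → rt; then MeNH(OMe)·HCl, pyridine, CH2Cl2, 0 °C → rt
Reagents that add atoms: N,O-dimethylhydroxylamine hydrochloride, CNOC.Cl
Why: Acid chloride formation and amidation to the Weinreb amide; the α-carbon is quaternary, so neither ketene formation nor migration of the double bond into conjugation is possible.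

Step 2
Reactants: 3 N-methoxy-N,2,2-trimethylbut-3-enamide
Product: 5 3,3-dimethylpent-1-en-4-yne, via 2,2-dimethylbut-3-enal 4 (not isolated)
Conditions: i-Bu2AlH, THF, −78 °C; then MeOH, K2CO3, dimethyl (1-diazo-2-oxopropyl)phosphonate, −78 °C → rt
Reagents that add atoms: dimethyl (1-diazo-2-oxopropyl)phosphonate, CC(=O)C(=[N+]=[N-])P(=O)(OC)OC
Why: Hydride reduction of the Weinreb amide stops at the chelated aluminium aminal, which releases the non-enolisable aldehyde 4 on addition of methanol; Seyferth–Gilbert homologation with the Ohira–Bestmann reagent then gives the terminal alkyne in one pot. The aldehyde is never isolated, and the volatile enyne should be extracted into pentane, dried, assayed and used as a solution.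

Step 3
Reactants: 5 3,3-dimethylpent-1-en-4-yne; 6 2-iodoaniline
Product: 7 2-(3,3-dimethylpent-4-en-1-yn-1-yl)aniline
Conditions: PdCl2(PPh3)2 (2 mol %), CuI (4 mol %), Et3N, THF, rt
Reagents that add atoms: none
Why: Sonogashira coupling of an aryl iodide with a terminal alkyne at room temperature; the free aniline is tolerated and does not cyclise under these conditions, and the vinyl group on the quaternary carbon is inert.

Step 4
Reactants: 7 2-(3,3-dimethylpent-4-en-1-yn-1-yl)aniline
Product: 8 N-[2-(3,3-dimethylpent-4-en-1-yn-1-yl)phenyl]-2,2,2-trifluoroacetamide
Conditions: (CF3CO)2O, pyridine, CH2Cl2, 0 °C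
Reagents that add atoms: trifluoroacetic anhydride, O=C(OC(=O)C(F)(F)F)C(F)(F)F
Why: N-acylation of the aniline; the trifluoroacetyl group makes the N–H acidic enough for carbonate to form the amidate in the key step, and it is lost there without a separate operation.

Step 5
Reactants: 9 indole
Product: 11 3-iodo-1-tosylindole, via 3-iodo-1H-indole 10 (not isolated)
Conditions: I2, KOH, DMF, rt; then TsCl, 0 °C → rt
Reagents that add atoms: iodine, [I][I]; 4-methylbenzenesulfonyl chloride, Cc1ccc(cc1)S(=O)(=O)Cl
Why: Electrophilic iodination of the indolide at C3 followed by N-sulfonylation in the same flask; the unstable 3-iodoindole 10 is trapped as the stable sulfonamide.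

Step 6
Reactants: 12 1,2,4,5-tetramethoxybenzene; 11 3-iodo-1-tosylindole
Product: 15 3-(2,3,5,6-tetramethoxyphenyl)-1-tosylindole, via (2,3,5,6-tetramethoxyphenyl)lithium 13 (not isolated), via chloro(2,3,5,6-tetramethoxyphenyl)zinc 14 (not isolated)
Conditions: n-BuLi, THF, 0 °C → rt; ZnCl2, THF, 0 °C → rt; then 11, Pd(PPh3)4 (5 mol %), THF, 60 °C
Reagents that add atoms: none
Why: Directed ortho-lithiation between two methoxy groups, transmetalation to zinc and Negishi coupling with the unhindered 3-iodoindole. Arene 12 is used in slight excess over n-BuLi, so no alkyllithium is left to attack the sulfonamide, and the arylzinc does not deprotonate C2 of 11. Only one position of 12 reacts, so a single coupling is assured.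

Step 7
Reactants: 15 3-(2,3,5,6-tetramethoxyphenyl)-1-tosylindole
Product: 16 3-(4-iodo-2,3,5,6-tetramethoxyphenyl)-1-tosylindole
Conditions: N-iodosuccinimide, CF3CO2H (cat.), MeCN, 0 °C → rt, dark
Reagents that add atoms: N-iodosuccinimide, O=C1CCC(=O)N1I
Why: Electrophilic aromatic iodination at the one free position of the central ring, which is activated by two ortho methoxy groups; the N-sulfonyl indole, with C3 blocked, is far less nucleophilic and should stay untouched.

Step 8
Reactants: 8 N-[2-(3,3-dimethylpent-4-en-1-yn-1-yl)phenyl]-2,2,2-trifluoroacetamide; 16 3-(4-iodo-2,3,5,6-tetramethoxyphenyl)-1-tosylindole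
Product: 18 2-(2-methylbut-3-en-2-yl)-3-[2,3,5,6-tetramethoxy-4-(1-tosylindol-3-yl)phenyl]-1H-indole, via N-trifluoroacetylindole 17 (not isolated)
Conditions: Pd(PPh3)4 (10 mol %), Cs2CO3, MeCN, 80 °C
Reagents that add atoms: none
Why: This is the Cacchi aminopalladation–reductive elimination indole synthesis, and the closest known reaction type is exactly this preparation of 2-alkyl-3-aryl indoles from aryl iodides and o-alkynyl trifluoroacetanilides. Zerovalent palladium inserts into the C–I bond of 16, and the arylpalladium iodide binds the alkyne of the caesium amidate of 8. The amidate nitrogen attacks the alkyne carbon bearing the quaternary substituent from the side opposite to palladium (anti aminopalladation), which closes the pyrrole ring in a 5-endo-dig mode and forms N1–C2. Reductive elimination from the 3-indolyl(aryl)palladium species forms the C3–aryl bond and returns zerovalent palladium; crowding at the metal speeds this step. The N-trifluoroacetyl indole 17 is cleaved by carbonate in the flask, so 18 should be obtained with a free N–H. No stereocentre is formed. The step needs selectivity for the alkyne over the vinyl group and for aryl transfer over simple cyclisation of 8: the amidate sits five atoms from the alkyne, the vinyl group is neopentyl-like and faces a palladium centre flanked by two methoxy groups, and 8 is used in excess and added in portions so that amidate is present whenever arylpalladium is. The quaternary carbon arrives on the alkyne, so no bond to a preformed crowded indole has to be made.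

Step 9
Reactants: 18 2-(2-methylbut-3-en-2-yl)-3-[2,3,5,6-tetramethoxy-4-(1-tosylindol-3-yl)phenyl]-1H-indole
Product: 19 2,5-dimethoxy-3-[2-(2-methylbut-3-en-2-yl)-1H-indol-3-yl]-6-(1-tosylindol-3-yl)cyclohexa-2,5-diene-1,4-dione
Conditions: (NH4)2Ce(NO3)6, MeCN/H2O (3:1), 0 °C
Reagents that add atoms: water, O
Why: Oxidative demethylation of a p-dimethoxyarene by tetravalent cerium: the arene radical cation takes up water at two para methoxy-bearing carbons and loses methanol, and either para pair gives the same quinone. The sulfonylated indole A is too electron-poor to be oxidised, and the free indole B has both C2 and C3 substituted and shielded. The isolated alkene is inert.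

Step 10
Reactants: 19 2,5-dimethoxy-3-[2-(2-methylbut-3-en-2-yl)-1H-indol-3-yl]-6-(1-tosylindol-3-yl)cyclohexa-2,5-diene-1,4-dione
Product: 20 2,5-dimethoxy-3-[2-(2-methylbut-3-en-2-yl)-1H-indol-3-yl]-6-(1H-indol-3-yl)cyclohexa-2,5-diene-1,4-dione
Conditions: Cs2CO3, MeOH/THF (1:2), rt
Reagents that add atoms: none
Why: Methanolysis of an N-sulfonyl indole: methoxide attacks sulfur, and the indolide is a good leaving group because the quinone at C3 makes it a vinylogous amide anion. Addition–elimination of methoxide at the methoxy-bearing quinone carbons is degenerate, and no reductant is present, so the quinone should survive under dry, air-free conditions.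

## Compound list

1 | 2,2-dimethylbut-3-enoic acid | C=CC(C)(C)C(=O)O | starting material
2 | 2,2-dimethylbut-3-enoyl chloride | C=CC(C)(C)C(=O)Cl | intermediate (not isolated)
3 | N-methoxy-N,2,2-trimethylbut-3-enamide | C=CC(C)(C)C(=O)N(C)OC | intermediate
4 | 2,2-dimethylbut-3-enal | C=CC(C)(C)C=O | intermediate (not isolated)
5 | 3,3-dimethylpent-1-en-4-yne | C=CC(C)(C)C#C | intermediate
6 | 2-iodoaniline | Nc1ccccc1I | starting material
7 | 2-(3,3-dimethylpent-4-en-1-yn-1-yl)aniline | C=CC(C)(C)C#Cc1ccccc1N | intermediate
8 | N-[2-(3,3-dimethylpent-4-en-1-yn-1-yl)phenyl]-2,2,2-trifluoroacetamide | C=CC(C)(C)C#Cc1ccccc1NC(=O)C(F)(F)F | intermediate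
9 | indole | c1ccc2[nH]ccc2c1 | starting material
10 | 3-iodo-1H-indole | Ic1c[nH]c2ccccc12 | intermediate (not isolated)
11 | 3-iodo-1-tosylindole (3-iodo-1-(4-methylbenzenesulfonyl)-1H-indole) | Cc1ccc(cc1)S(=O)(=O)n1cc(I)c2ccccc12 | intermediate
12 | 1,2,4,5-tetramethoxybenzene | COc1cc(OC)c(OC)cc1OC | starting material
13 | (2,3,5,6-tetramethoxyphenyl)lithium | [Li]c1c(OC)c(OC)cc(OC)c1OC | intermediate (not isolated)
14 | chloro(2,3,5,6-tetramethoxyphenyl)zinc | Cl[Zn]c1c(OC)c(OC)cc(OC)c1OC | intermediate (not isolated)
15 | 3-(2,3,5,6-tetramethoxyphenyl)-1-tosylindole | COc1cc(OC)c(OC)c(-c2cn(S(=O)(=O)c3ccc(C)cc3)c3ccccc23)c1OC | intermediate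
16 | 3-(4-iodo-2,3,5,6-tetramethoxyphenyl)-1-tosylindole | COc1c(OC)c(I)c(OC)c(OC)c1-c1cn(S(=O)(=O)c2ccc(C)cc2)c2ccccc12 | intermediate
17 | 2,2,2-trifluoro-1-{2-(2-methylbut-3-en-2-yl)-3-[2,3,5,6-tetramethoxy-4-(1-tosylindol-3-yl)phenyl]indol-1-yl}ethanone | COc1c(OC)c(-c2cn(S(=O)(=O)c3ccc(C)cc3)c3ccccc23)c(OC)c(OC)c1-c1c(C(C)(C)C=C)n(C(=O)C(F)(F)F)c2ccccc12 | intermediate (not isolated)
18 | 2-(2-methylbut-3-en-2-yl)-3-[2,3,5,6-tetramethoxy-4-(1-tosylindol-3-yl)phenyl]-1H-indole | COc1c(OC)c(-c2cn(S(=O)(=O)c3ccc(C)cc3)c3ccccc23)c(OC)c(OC)c1-c1c(C(C)(C)C=C)[nH]c2ccccc12 | intermediate
19 | 2,5-dimethoxy-3-[2-(2-methylbut-3-en-2-yl)-1H-indol-3-yl]-6-(1-tosylindol-3-yl)cyclohexa-2,5-diene-1,4-dione | C=CC(C)(C)c1[nH]c2ccccc2c1C1=C(OC)C(=O)C(c2cn(S(=O)(=O)c3ccc(C)cc3)c3ccccc23)=C(OC)C1=O | intermediate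
20 | 2,5-dimethoxy-3-[2-(2-methylbut-3-en-2-yl)-1H-indol-3-yl]-6-(1H-indol-3-yl)cyclohexa-2,5-diene-1,4-dione | C=CC(C)(C)c1[nH]c2ccccc2c1C1=C(OC)C(=O)C(c2c[nH]c3ccccc23)=C(OC)C1=O | target

## Step count and least certain steps

Total step count: 10. Longest linear sequence: 7 steps (steps 1, 2, 3, 4, 8, 9 and 10); the other branch (steps 5, 6 and 7) joins at step 8.

Step 8 (key step). The most likely failure is that 8 cyclises without taking up the aryl group. Oxidative addition to the doubly ortho-substituted, electron-rich iodide 16 and binding of the tert-alkyl-substituted alkyne are both slow, so base- or palladium-mediated ring closure followed by protonation can win. Arylation of the vinyl group and reduction of the C–I bond are lesser drains. The fallback builds the same indole by a Larock heteroannulation, in which the crowded aryl group is on the alkyne and not on palladium. It sets out from 16 and uses 5 and 6. Sonogashira coupling of 16 with 5 (PdCl2(PPh3)2, CuI, Et3N, DMF, 70 °C) should give 3-[4-(3,3-dimethylpent-4-en-1-yn-1-yl)-2,3,5,6-tetramethoxyphenyl]-1-tosylindole F1. Annulation of F1 with 6 (Pd(OAc)2, LiCl, K2CO3, DMF, 100 °C) places the aniline carbon on the alkyne carbon remote from the tert-alkyl group and nitrogen on the carbon that bears it. The fallback comes back to the route at 18.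

Step 9. The one-electron oxidant may attack the free indole B, or two adjacent methoxy groups may be lost to give an ortho-quinone, in competition with the desired para oxidative demethylation. The fallback avoids a one-electron oxidant altogether and sets out from 18. Exhaustive O-demethylation with BBr3 (CH2Cl2, −78 → 0 °C) should give 3-[2-(2-methylbut-3-en-2-yl)-1H-indol-3-yl]-6-(1-tosylindol-3-yl)benzene-1,2,4,5-tetrol F2. F2 is oxidised by air during work-up to 2,5-dihydroxy-3-[2-(2-methylbut-3-en-2-yl)-1H-indol-3-yl]-6-(1-tosylindol-3-yl)cyclohexa-2,5-diene-1,4-dione F3. O-Methylation of the two vinylogous acid hydroxyls of F3 with Me3SiCHN2 (MeOH/toluene, 0 °C → rt) comes back to the route at 19.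

Step 10. Attack of hydroxide from adventitious water on the vinylogous ester, or base-induced decomposition of the quinone, may outrun N–S cleavage. The fallback reverses the order of the last two operations and sets out from 18. Reductive detosylation with Mg in MeOH (sonication, rt) should give 3-[4-(1H-indol-3-yl)-2,3,5,6-tetramethoxyphenyl]-2-(2-methylbut-3-en-2-yl)-1H-indole F4. Oxidation of F4 with (NH4)2Ce(NO3)6 (MeCN/H2O, 0 °C) comes back to the route at 20. The price is that indole A then faces the oxidant with a free N–H and a free C2.

Step 7. Iodination may go to the indole ring, or the iodonium source may oxidatively demethylate the electron-rich ring, instead of substituting the single free position. The fallback installs the halogen before the indole is attached. It sets out from 12 and 11. Double iodination of 12 (N-iodosuccinimide, CF3CO2H, MeCN), where both free positions are equivalent, should give 1,4-diiodo-2,3,5,6-tetramethoxybenzene F5. Miyaura borylation of 11 (bis(pinacolato)diboron, PdCl2(dppf), KOAc, dioxane, 90 °C) should give 3-(4,4,5,5-tetramethyl-1,3,2-dioxaborolan-2-yl)-1-tosylindole F6. Suzuki coupling of F6 with a threefold excess of F5 (Pd(PPh3)4, K3PO4, dioxane/H2O, 80 °C), with recovery of unreacted F5, comes back to the route at 16. Some double coupling is the expected cost.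

## Further compounds

F1 | step 8 | 3-[4-(3,3-dimethylpent-4-en-1-yn-1-yl)-2,3,5,6-tetramethoxyphenyl]-1-tosylindole | C=CC(C)(C)C#Cc1c(OC)c(OC)c(-c2cn(S(=O)(=O)c3ccc(C)cc3)c3ccccc23)c(OC)c1OC
F2 | step 9 | 3-[2-(2-methylbut-3-en-2-yl)-1H-indol-3-yl]-6-(1-tosylindol-3-yl)benzene-1,2,4,5-tetrol | C=CC(C)(C)c1[nH]c2ccccc2c1-c1c(O)c(O)c(-c2cn(S(=O)(=O)c3ccc(C)cc3)c3ccccc23)c(O)c1O
F3 | step 9 | 2,5-dihydroxy-3-[2-(2-methylbut-3-en-2-yl)-1H-indol-3-yl]-6-(1-tosylindol-3-yl)cyclohexa-2,5-diene-1,4-dione | C=CC(C)(C)c1[nH]c2ccccc2c1C1=C(O)C(=O)C(c2cn(S(=O)(=O)c3ccc(C)cc3)c3ccccc23)=C(O)C1=O
F4 | step 10 | 3-[4-(1H-indol-3-yl)-2,3,5,6-tetramethoxyphenyl]-2-(2-methylbut-3-en-2-yl)-1H-indole | COc1c(OC)c(-c2c[nH]c3ccccc23)c(OC)c(OC)c1-c1c(C(C)(C)C=C)[nH]c2ccccc12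
F5 | step 7 | 1,4-diiodo-2,3,5,6-tetramethoxybenzene | COc1c(OC)c(I)c(OC)c(OC)c1I
F6 | step 7 | 3-(4,4,5,5-tetramethyl-1,3,2-dioxaborolan-2-yl)-1-tosylindole | Cc1ccc(cc1)S(=O)(=O)n1cc(B2OC(C)(C)C(C)(C)O2)c2ccccc12
A1 | alternative 1 | 4-hydroxy-3-methoxy-4-[(E)-2-methoxy-1-(1-triisopropylsilylindol-3-yl)ethenyl]-2-[2-(2-methylbut-3-en-2-yl)-1-(2-trimethylsilylethoxymethyl)indol-3-yl]cyclobut-2-en-1-one (racemic) | CO/C=C(/C1(O)C(OC)=C(c2c(C(C)(C)C=C)n(COCC[Si](C)(C)C)c3ccccc23)C1=O)c1cn([Si](C(C)C)(C(C)C)C(C)C)c2ccccc12
A2 | alternative 1 | 2,5-dimethoxy-3-[2-(2-methylbut-3-en-2-yl)-1-(2-trimethylsilylethoxymethyl)indol-3-yl]-6-(1-triisopropylsilylindol-3-yl)benzene-1,4-diol | COc1c(O)c(-c2c(C(C)(C)C=C)n(COCC[Si](C)(C)C)c3ccccc23)c(OC)c(O)c1-c1cn([Si](C(C)C)(C(C)C)C(C)C)c2ccccc12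
A3 | alternative 2 | 4,4,5,5-tetramethyl-2-(2-methylbut-3-en-2-yl)-1,3,2-dioxaborolane | C=CC(C)(C)B1OC(C)(C)C(C)(C)O1
A4 | alternative 2 | lithium [1-(tert-butoxycarbonyl)indol-2-yl](2-methylbut-3-en-2-yl)(pinacolato)borate | [Li+].C=CC(C)(C)[B-]1(OC(C)(C)C(C)(C)O1)c1cc2ccccc2n1C(=O)OC(C)(C)C
A5 | alternative 2 | tert-butyl 2-(2-methylbut-3-en-2-yl)-3-[2,3,5,6-tetramethoxy-4-(1-tosylindol-3-yl)phenyl]indole-1-carboxylate | COc1c(OC)c(-c2cn(S(=O)(=O)c3ccc(C)cc3)c3ccccc23)c(OC)c(OC)c1-c1c(C(C)(C)C=C)n(C(=O)OC(C)(C)C)c2ccccc12
A6 | alternative 3 | 2,4-dimethoxy-3-(1-triisopropylsilylindol-3-yl)cyclobut-2-en-1-one (racemic) | COC1C(=O)C(OC)=C1c1cn([Si](C(C)C)(C(C)C)C(C)C)c2ccccc12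
A7 | alternative 3 | 3-(methoxyethynyl)-2-(2-methylbut-3-en-2-yl)-1-(2-trimethylsilylethoxymethyl)indole | COC#Cc1c(C(C)(C)C=C)n(COCC[Si](C)(C)C)c2ccccc12
A8 | alternative 3 | 3,4,6-trimethoxy-2-[2-(2-methylbut-3-en-2-yl)-1-(2-trimethylsilylethoxymethyl)indol-3-yl]-5-(1-triisopropylsilylindol-3-yl)phenol | COc1c(O)c(-c2c(C(C)(C)C=C)n(COCC[Si](C)(C)C)c3ccccc23)c(OC)c(OC)c1-c1cn([Si](C(C)C)(C(C)C)C(C)C)c2ccccc12
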